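The ten-membered carbocycle C1–C10 is read as the open valence isomer of a cyclohexa-1,3-diene. The C1–C10 epoxide (a masked E-alkene) and the Z-alkene C4=C5 are bridged by C2–C3, so a bond between C5 and C10 would give a cis-fused decalin (rings A and B). Light cleaves exactly this bond in a conrotatory 6π opening. In one operation it delivers the germacrane ring, both alkene geometries and the C3 oxygen as an enol ester, with no macrocyclisation. The precursor is a 13-nor-eudesmanolide: ring A is a 3-acetoxy-1,3-diene, and ring B is a chair locked by the trans-fused C6/C7 γ-lactone and bearing the axial C8 silyl ether.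

Key step: step 13

Notation: eudesmane/germacrane numbering is used throughout (C14 = methyl on C10, C15 = methyl on C4, C11/C12 = lactone CH2/C=O, C13 = exocyclic methylene). α and β mean below and above the plane in the usual drawing with ring A on the left and C10 at the top.
Descriptor remark: in the trienyl acetate the C2=C3 bond is cis within the ring, but acetoxy outranks C4, so its CIP descriptor is E and the compound is the (1(10)E,2E,4Z)-triene.
Design remark: of the two possible cis-fused diastereomers, only the one with H-5 and CH3-14 on the same face as the lactone oxygen O6 holds C5–C6 pseudoaxial on ring A. The route is built to give this isomer, and as one enantiomer.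
Ligand remark: BINOL in step 3 is defined as the enantiomer whose titanium complex gives the drawn configuration.
Remark: C4, C9 and C11 carry temporary stereocentres, drawn as expected from the reactions that form them. All are erased later.

Step 1
Reactants: 1 2-methoxy-6-methylphenol
Product: 2 2-methoxy-6-methyl-1,4-benzoquinone
Conditions: O2 (1 atm), Co(salen) (5 mol %), DMF, rt
Reagents that add atoms: dioxygen O=O
Why: Cobalt–salen-catalysed aerobic oxidation of a phenol with a free para position is a standard entry to 1,4-benzoquinones, the two ortho substituents blocking oxidative coupling.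

Step 2
Reactants: 3 pent-1-en-3-one
Product: 4 (Z)-3-(triisopropylsilyloxy)penta-1,3-diene
Conditions: i-Pr3SiOTf, Et3N, CH2Cl2, 0 °C
Reagents that add atoms: triisopropylsilyl triflate CC(C)[Si](C(C)C)(C(C)C)OS(=O)(=O)C(F)(F)F
Why: Soft enolisation of an ethyl ketone with a silyl triflate and a tertiary amine gives the 2-silyloxydiene mainly as the Z enol ether, whose methyl group points away from the vinyl group as a Diels–Alder reaction requires.

Step 3
Reactants: 2 2-methoxy-6-methyl-1,4-benzoquinone; 4 (Z)-3-(triisopropylsilyloxy)penta-1,3-diene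
Product: 5 cis-fused adduct 2-methoxy-5,8a-dimethyl-6-(triisopropylsilyloxy)-4a,5,8,8a-tetrahydronaphthalene-1,4-dione (C6 and C9 ketones, 8-OMe, H-5 α, CH3-14 α, CH3-15 β)
Conditions: BINOL (30 mol %, the enantiomer that furnishes 5), TiCl2(Oi-Pr)2 (30 mol %), toluene, −60 → −10 °C
Reagents that add atoms: none
Why: In this Lewis-acid-catalysed endo Diels–Alder reaction titanium is chelated by the methoxy oxygen and the neighbouring carbonyl (future C9), which leaves only the methyl-bearing C5=C10 alkene reactive and pairs its CH terminus (C5) with the nucleophilic C4 of the diene; suprafacial addition fixes H-5 and CH3-14 cis, the endo mode fixes C4, and the BINOL ligand selects the quinone face, as is known for this type of diene with related methoxy(methyl)benzoquinones.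

Step 4
Reactants: 5 cis-fused adduct
Product: 7 α-ketol enone (9β-hydroxy-8-oxo-Δ6; ring A unchanged), via enol ether diol 6 (not isolated)
Conditions: LiAlH4, Et2O, −78 → 0 °C, aqueous NaOH work-up; crude 6, PPTS (cat.), acetone–H2O, 0 °C
Reagents that add atoms: water O
Why: 1,2-Reduction of both carbonyl groups followed by mild acid is a Stork–Danheiser-type transposition, in which the C6 hydroxyl (vinylogous to the methoxy group) ionises and water unmasks the C8 ketone next to a C6=C7 alkene while the hindered silyl enol ether survives; convex-face hydride attack sets the C6 and C9 carbinols, neither of which is kept.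

Step 5
Reactants: 7 α-ketol enone
Product: 8 ketol acetate (9β-OAc)
Conditions: Ac2O, DMAP, pyridine, CH2Cl2, rt
Reagents that add atoms: acetic anhydride CC(=O)OC(C)=O
Why: DMAP-catalysed acetylation turns the neopentyl ketol hydroxyl into a leaving group for electron-transfer cleavage and creates no stereocentre.

Step 6
Reactants: 8 ketol acetate
Product: 9 cis-fused Δ6-en-8-one (C9 now CH2)
Conditions: SmI2 (2.2 equiv), MeOH, THF, −78 °C
Reagents that add atoms: none
Why: In the samarium diiodide reduction of an α-acyloxy ketone the ketyl expels acetate and the cross-conjugated enolate is protonated at C9, which removes the oxygen that served only to activate the dienophile.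

Step 7
Reactants: 9 cis-fused Δ6-en-8-one; 10 tert-butyl bromoacetate
Product: 12 keto ester (6α-SiMe2Ph; 7β-CH2CO2t-Bu; 8-oxo), via lithium enolate 11 (not isolated)
Conditions: (PhMe2Si)2CuLi, THF, −78 °C; then 10, DMPU, −78 → −20 °C
Reagents that add atoms: lithium bis(dimethylphenylsilyl)cuprate [Li+].C[Si](C)(c1ccccc1)[Cu-][Si](C)(C)c1ccccc1
Why: In this conjugate silylcupration with in situ enolate alkylation the silyl nucleophile adds to C6 on the convex face (the face of H-5, anti to the C4–C5 bond), and the regiodefined enolate is alkylated at C7 anti to the bulky silyl group, so the masked C6 oxygen and the acetate arm become trans.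

Step 8
Reactants: 12 keto ester
Product: 13 8β-alcohol
Conditions: LiBH(s-Bu)3 (L-Selectride), THF, −78 °C; H2O
Reagents that add atoms: none
Why: With the C6 and C7 substituents equatorial and C1 axial on C10, the bulky trialkylborohydride can only arrive along the equatorial trajectory from the α face and gives the axial 8β-alcohol cis to the C7 arm, the tert-butyl ester resisting lactonisation at low temperature.

Step 9
Reactants: 13 8β-alcohol
Product: 14 8β-tert-butyldimethylsilyl ether
Conditions: t-BuMe2SiOTf, 2,6-lutidine, CH2Cl2, −78 → 0 °C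
Reagents that add atoms: tert-butyldimethylsilyl triflate CC(C)(C)[Si](C)(C)OS(=O)(=O)C(F)(F)F
Why: A silyl triflate with a hindered pyridine base silylates even an axial secondary alcohol and blocks O8, so that only O6 can later lactonise.

Step 10
Reactants: 14 8β-silyl ether
Product: 15 1-en-3-one
Conditions: Pd(OAc)2 (1.1 equiv), MeCN, 40 °C
Reagents that add atoms: none
Why: In the Saegusa–Ito oxidation palladation at C2 of the silyl enol ether and β-hydride elimination of a C1 hydrogen give the C1=C2 enone regiospecifically, because the position of the enol ether was fixed by the cycloaddition.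

Step 11
Reactants: 15 1-en-3-one
Product: 17 cis-fused 3-oxo-13-nor-eudesm-1-en-12,6α-olide 8β-silyl ether, via hydroxy ester 16 (not isolated)
Conditions: Hg(OAc)2, AcOOH, AcOH, rt; then p-TsOH·H2O (cat.), CH2Cl2, rt
Reagents that add atoms: peracetic acid CC(=O)OO
Why: Fleming–Tamao oxidation (mercuridesilylation of the phenyl group, then a peracid-induced shift from silicon to oxygen) replaces silicon by hydroxyl with retention at C6, the electron-poor enone being inert to peracetic acid, and acid-catalysed transesterification of the diequatorial γ-hydroxy ester closes the trans-fused lactone.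

Step 12
Reactants: 17 lactone enone
Product: 19 3-acetoxy-13-nor-eudesma-1,3-dien-12,6α-olide 8β-silyl ether (H-5 α; CH3-14 α), via potassium dienolate 18 (not isolated)
Conditions: KN(SiMe3)2 (1.05 equiv), THF, −78 °C; Ac2O
Reagents that add atoms: acetic anhydride CC(=O)OC(C)=O
Why: The ketone can enolise only towards C4 because C10 is quaternary, it is clearly more acidic than the lactone, and O-acetylation of the potassium dienolate gives the linear 1,3-dienyl acetate while erasing the C4 stereocentre.

Step 13
Reactants: 19 cis-fused dienyl acetate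
Product: 20 (1(10)E,2E,4Z)-3-acetoxy-13-nor-germacra-1(10),2,4-trien-12,6α-olide 8β-silyl ether
Conditions: hν (254 nm, low-pressure mercury lamp, quartz), degassed Et2O, −78 °C, partial conversion; solution kept cold and used at once
Reagents that add atoms: none
Why: Excitation of the s-cis diene of ring A triggers the photochemically allowed conrotatory 6π electrocyclic opening, which cleaves the C5–C10 σ bond and shifts the π bonds to C10=C1, C2=C3 and C4=C5. The closest known reaction type is the low-temperature 254 nm opening of eudesma-1,3-dienes and their 3-acetoxy derivatives to germacratrienes, with the provitamin D to previtamin D change as the parent case. No ring is closed by bond formation: the ten-membered ring appears when rings A and B lose their shared bond, and the γ-lactone is a spectator. No stereocentre is formed, C5 and C10 are erased, and C6, C7 and C8 are untouched. Because C6 and C9 sit on one face of ring A, conrotation must give one ring-cis and one ring-trans terminus, so torquoselectivity is the selectivity needed; the lactone-locked chair of ring B holds C5–C6 pseudoaxial and C10–C9 pseudoequatorial on the twisted diene, so that continuing the ground-state helicity turns C6 inward (4Z) and C9 outward (1(10)E), whereas the opposite sense would also press C6 against the C4 methyl group. Low temperature, degassing and partial conversion limit thermal disrotatory re-closure, [1,7]-hydrogen shift and secondary photoproducts.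

Step 14
Reactants: 20 trienyl acetate
Product: 21 3-oxo-13-nor-germacra-1(10)E,4Z-dien-12,6α-olide 8β-silyl ether
Conditions: K2CO3 (0.2 equiv), MeOH–Et2O, −30 °C; pH 7 buffer
Reagents that add atoms: none
Why: Transesterification of the enol ester frees the trienolate, which is protonated kinetically at the α-carbon C2, so C1=C10 stays E and out of conjugation while C4=C5 becomes the Z-enone; unreacted 19 is returned to 17 by the same treatment and can be recycled through step 12.

Step 15
Reactants: 21 dienone lactone
Product: 22 (3S)-allylic alcohol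
Conditions: (R)-2-methyl-CBS-oxazaborolidine (20 mol %), catecholborane, toluene, −78 °C
Reagents that add atoms: none
Why: In the Corey–Bakshi–Shibata reduction the α-methyl-substituted alkenyl arm (C4) acts as the large and the C2 methylene as the small substituent, so the (R)-oxazaborolidine delivers hydride to the face that gives the 3S carbinol, 1,2-selectively and without touching the lactone or the isolated alkene.

Step 16
Reactants: 22 (3S)-allylic alcohol
Product: 26 (3S)-3-hydroxygermacra-1(10)E,4Z,11(13)-trien-12,6α-olide 8β-silyl ether, via dilithio alkoxide enolate 23 (not isolated), via Mannich base 24 (not isolated), via methiodide 25 (not isolated)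
Conditions: LiN(i-Pr)2 (2.5 equiv), THF, −78 °C; Me2N=CH2 I, −78 °C → rt; MeI, THF–MeOH, rt; aq. NaHCO3, CH2Cl2
Reagents that add atoms: Eschenmoser's salt C[N+](C)=C.[I-]; iodomethane CI (its carbon is carried by 25 only and leaves as trimethylamine)
Why: This Mannich-type α-methylenation of a lactone enolate followed by quaternisation and Hofmann-type elimination is run on the alkoxide–enolate dianion before any acylation, which avoids competing ester enolates; the aminomethyl group enters anti to C8 and its stereocentre vanishes in the elimination.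

Step 17
Reactants: 26 hydroxy α-methylene lactone
Product: 27 3-isobutyrate
Conditions: (i-PrCO)2O, DMAP, Et3N, CH2Cl2, 0 °C
Reagents that add atoms: isobutyric anhydride CC(C)C(=O)OC(=O)C(C)C
Why: DMAP-catalysed acylation of the allylic alcohol takes place at oxygen, so C3 keeps its configuration.

Step 18
Reactants: 27 3-isobutyrate
Product: 28 8β-alcohol
Conditions: HF·pyridine, pyridine, THF, 0 °C → rt
Reagents that add atoms: none
Why: Buffered hydrogen fluoride cleaves the secondary silyl ether through Si–F bond formation under non-basic conditions that spare the α-methylene lactone, the allylic ester and the diene, and the step is placed before the acid-sensitive epoxide exists.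

Step 19
Reactants: 29 methyl angelate
Product: 30 (Z)-2-methylbut-2-en-1-ol
Conditions: LiAlH4, Et2O, 0 °C
Reagents that add atoms: none
Why: Hydride reduction of the α,β-unsaturated ester gives the allylic alcohol with retention of the Z geometry.

Step 20
Reactants: 30 (Z)-2-methylbut-2-en-1-ol
Product: 31 [(2S,3R)-2,3-dimethyloxiran-2-yl]methanol
Conditions: Ti(Oi-Pr)4 (15 mol %), L-(+)-diethyl tartrate (18 mol %), t-BuOOH, 4 Å MS, CH2Cl2, −20 °C
Reagents that add atoms: tert-butyl hydroperoxide CC(C)(C)OO
Why: In the Sharpless asymmetric epoxidation the L-(+)-tartrate delivers oxygen to the face that gives 2S epoxy alcohols, and syn addition to the Z alkene makes C3 R with CH2OH and the C3 methyl cis.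

Step 21
Reactants: 31 epoxy alcohol
Product: 32 (2R,3R)-2,3-epoxy-2-methylbutanoic acid (epoxyangelic acid)
Conditions: RuCl3·xH2O (2 mol %), NaIO4, EtOAc–MeCN–H2O, rt
Reagents that add atoms: sodium periodate [Na+].[O-]I(=O)(=O)=O; water O
Why: Ruthenium tetroxide generated catalytically from RuCl3 and periodate oxidises the primary epoxy alcohol to the acid without opening the epoxide, the stereocentres being untouched and C2 merely changing its descriptor to R.

Step 22
Reactants: 28 8β-alcohol; 32 (2R,3R)-epoxyangelic acid
Product: 34 3-isobutyrate 8-epoxyangelate of the 1(10)E,4Z,11(13)-trienolide, via mixed anhydride 33 (not isolated)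
Conditions: 2,4,6-Cl3C6H2COCl, Et3N, toluene, rt; then 28, DMAP, toluene, rt
Reagents that add atoms: 2,4,6-trichlorobenzoyl chloride O=C(Cl)c1c(Cl)cc(Cl)cc1Cl (carried by 33 only, absent from 34)
Why: In the Yamaguchi esterification DMAP attacks the aliphatic carbonyl of the mixed anhydride because the aroyl carbonyl is shielded by two ortho chlorines, the acid has no α-hydrogen and cannot epimerise, and acylation at oxygen keeps C8.

Step 23
Reactants: 34 triene diester
Product: 35 target CNP0117882.2, (1R,3S,6R,7R,8R,10R)-1,10-epoxy-3-isobutyryloxy-8-[(2R,3R)-epoxyangeloyloxy]germacra-4Z,11(13)-dien-12,6-olide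
Conditions: mCPBA (1.05 equiv), NaHCO3, CH2Cl2, −20 → 0 °C
Reagents that add atoms: 3-chloroperoxybenzoic acid OOC(=O)c1cccc(Cl)c1
Why: In the Prilezhaev epoxidation the peracid picks the only electron-rich alkene (C4=C5 is flanked by two allylic C–O bonds, C11=C13 is conjugated to the lactone), syn addition turns the E geometry into the trans epoxide, and attack on the exposed outer face of the conformer with CH3-14 on the β side should give the 1R,10R isomer.

Compound list
1 | 2-methoxy-6-methylphenol | COc1cccc(C)c1O | starting material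
2 | 2-methoxy-6-methyl-1,4-benzoquinone | COC1=CC(=O)C=C(C)C1=O | intermediate
3 | pent-1-en-3-one | CCC(=O)C=C | starting material
4 | (Z)-3-(triisopropylsilyloxy)penta-1,3-diene | C/C=C(/C=C)O[Si](C(C)C)(C(C)C)C(C)C | intermediate
5 | cis-fused Diels–Alder adduct | COC1=CC(=O)[C@H]2[C@@H](C)C(O[Si](C(C)C)(C(C)C)C(C)C)=CC[C@@]2(C)C1=O | intermediate
6 | enol ether diol (6β,9β) | COC1=C[C@@H](O)[C@H]2[C@@H](C)C(O[Si](C(C)C)(C(C)C)C(C)C)=CC[C@@]2(C)[C@H]1O | intermediate
7 | α-ketol enone | O=C1C=C[C@H]2[C@@H](C)C(O[Si](C(C)C)(C(C)C)C(C)C)=CC[C@@]2(C)[C@H]1O | intermediate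
8 | ketol acetate | O=C1C=C[C@H]2[C@@H](C)C(O[Si](C(C)C)(C(C)C)C(C)C)=CC[C@@]2(C)[C@H]1OC(C)=O | intermediate
9 | cis-fused Δ6-en-8-one | O=C1C=C[C@H]2[C@@H](C)C(O[Si](C(C)C)(C(C)C)C(C)C)=CC[C@@]2(C)C1 | intermediate
10 | tert-butyl bromoacetate | CC(C)(C)OC(=O)CBr | starting material
11 | lithium enolate (6α-silyl) | [Li+].[O-]C1=C[C@H]([Si](C)(C)c3ccccc3)[C@H]2[C@@H](C)C(O[Si](C(C)C)(C(C)C)C(C)C)=CC[C@@]2(C)C1 | intermediate
12 | keto ester | O=C1[C@@H](CC(=O)OC(C)(C)C)[C@H]([Si](C)(C)c3ccccc3)[C@H]2[C@@H](C)C(O[Si](C(C)C)(C(C)C)C(C)C)=CC[C@@]2(C)C1 | intermediate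
13 | 8β-alcohol | O[C@H]1[C@@H](CC(=O)OC(C)(C)C)[C@H]([Si](C)(C)c3ccccc3)[C@H]2[C@@H](C)C(O[Si](C(C)C)(C(C)C)C(C)C)=CC[C@@]2(C)C1 | intermediate
14 | 8β-silyl ether | CC(C)(C)[Si](C)(C)O[C@H]1[C@@H](CC(=O)OC(C)(C)C)[C@H]([Si](C)(C)c3ccccc3)[C@H]2[C@@H](C)C(O[Si](C(C)C)(C(C)C)C(C)C)=CC[C@@]2(C)C1 | intermediate
15 | 1-en-3-one | CC(C)(C)[Si](C)(C)O[C@H]1[C@@H](CC(=O)OC(C)(C)C)[C@H]([Si](C)(C)c3ccccc3)[C@H]2[C@@H](C)C(=O)C=C[C@@]2(C)C1 | intermediate
16 | 6α-hydroxy ester | CC(C)(C)[Si](C)(C)O[C@H]1[C@@H](CC(=O)OC(C)(C)C)[C@H](O)[C@H]2[C@@H](C)C(=O)C=C[C@@]2(C)C1 | intermediate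
17 | cis-fused lactone enone | O=C1O[C@@H]2[C@H]3[C@@H](C)C(=O)C=C[C@@]3(C)C[C@@H](O[Si](C)(C)C(C)(C)C)[C@H]2C1 | intermediate
18 | potassium dienolate | O=C1O[C@@H]2[C@H]3C(C)=C([O-])C=C[C@@]3(C)C[C@@H](O[Si](C)(C)C(C)(C)C)[C@H]2C1.[K+] | intermediate
19 | cis-fused dienyl acetate (key-step precursor) | O=C1O[C@@H]2[C@H]3C(C)=C(OC(C)=O)C=C[C@@]3(C)C[C@@H](O[Si](C)(C)C(C)(C)C)[C@H]2C1 | intermediate
20 | ten-membered trienyl acetate (key-step product) | O=C1O[C@@H]2/C=C(/C)\C(OC(C)=O)=C/C=C(\C)C[C@@H](O[Si](C)(C)C(C)(C)C)[C@H]2C1 | intermediate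
21 | 3-oxo dienolide | O=C1O[C@@H]2/C=C(/C)C(=O)C/C=C(\C)C[C@@H](O[Si](C)(C)C(C)(C)C)[C@H]2C1 | intermediate
22 | (3S)-allylic alcohol | O=C1O[C@@H]2/C=C(/C)[C@@H](O)C/C=C(\C)C[C@@H](O[Si](C)(C)C(C)(C)C)[C@H]2C1 | intermediate
23 | dilithio alkoxide enolate | [Li+].[Li+].[O-]C=1O[C@@H]2/C=C(/C)[C@@H]([O-])C/C=C(\C)C[C@@H](O[Si](C)(C)C(C)(C)C)[C@H]2C=1 | intermediate
24 | Mannich base | O=C1O[C@@H]2/C=C(/C)[C@@H](O)C/C=C(\C)C[C@@H](O[Si](C)(C)C(C)(C)C)[C@H]2[C@@H]1CN(C)C | intermediate
25 | methiodide | O=C1O[C@@H]2/C=C(/C)[C@@H](O)C/C=C(\C)C[C@@H](O[Si](C)(C)C(C)(C)C)[C@H]2[C@@H]1C[N+](C)(C)C.[I-] | intermediate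
26 | hydroxy α-methylene lactone | C=C1C(=O)O[C@@H]2/C=C(/C)[C@@H](O)C/C=C(\C)C[C@@H](O[Si](C)(C)C(C)(C)C)[C@@H]12 | intermediate
27 | 3-isobutyrate | C=C1C(=O)O[C@@H]2/C=C(/C)[C@@H](OC(=O)C(C)C)C/C=C(\C)C[C@@H](O[Si](C)(C)C(C)(C)C)[C@@H]12 | intermediate
28 | 8β-alcohol | C=C1C(=O)O[C@@H]2/C=C(/C)[C@@H](OC(=O)C(C)C)C/C=C(\C)C[C@@H](O)[C@@H]12 | intermediate
29 | methyl angelate | C/C=C(/C)C(=O)OC | starting material
30 | (Z)-2-methylbut-2-en-1-ol | C/C=C(/C)CO | intermediate
31 | (2S,3R)-epoxy alcohol | OC[C@]1(C)O[C@@H]1C | intermediate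
32 | (2R,3R)-epoxyangelic acid | OC(=O)[C@]1(C)O[C@@H]1C | intermediate
33 | mixed anhydride | O=C(OC(=O)[C@]1(C)O[C@@H]1C)c1c(Cl)cc(Cl)cc1Cl | intermediate
34 | triene diester | C=C1C(=O)O[C@@H]2/C=C(/C)[C@@H](OC(=O)C(C)C)C/C=C(\C)C[C@@H](OC(=O)[C@]3(C)O[C@@H]3C)[C@@H]12 | intermediate
35 | CNP0117882.2 | C=C1C(=O)O[C@@H]2/C=C(/C)[C@@H](OC(=O)C(C)C)C[C@H]3O[C@]3(C)C[C@@H](OC(=O)[C@]3(C)O[C@@H]3C)[C@@H]12 | target

Total step count: 23. Longest linear sequence: 19 (steps 1, 3–18, 22, 23).

Steps most likely to fail

Step 13. The photostationary mixture may stay poor in the triene. Over-irradiation may drain it into [1,7]-hydrogen-shift and bicyclo[3.1.0]hexene isomers. The triene may also re-close thermally while it is warmed for the carbonate methanolysis.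
Fallback, from 17 back to 21: the enol ester is replaced by a fluoride-labile enol silane, so that ring opening and unmasking become one cold, base-free operation.
- Soft enolisation of 17 with Et3SiOTf and Et3N gives the 3-triethylsilyloxy-1,3-diene F1.
- Irradiation at 254 nm and −78 °C gives the trienyl triethylsilyl ether F2.
- F2 is not warmed but treated in the same vessel at −78 °C with Et3N·3HF. The alkyl silyl ether at C8 reacts far more slowly, and protonation at C2 gives 21.
- Unopened F1 is returned to 17 by the same treatment and recycled.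

Step 3. The facial selectivity on the methyl-bearing alkene may be poor, or the Lewis acid may desilylate the diene and divert it into a stepwise Michael pathway.
Fallback, from 2 and 4 back to 9: absolute configuration is taken from a resolution that costs no extra step.
- The uncatalysed thermal cycloaddition in toluene gives the racemic adduct F3.
- LiAlH4 and then PPTS give, through the racemic diol F4, the racemic ketol F5.
- In place of acetylation, F5 is acylated with (1S)-camphanic chloride, DMAP and pyridine.
- The wanted camphanate F6 is separated from the diastereomeric camphanate F7 by crystallisation or chromatography, and its configuration is read from a crystal structure against the camphanoyl group.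
- SmI2 expels the α-acyloxy group from F6 exactly as in step 6 and gives 9 as one enantiomer.

Step 23. The facial selectivity may be poor if both orientations of the C1=C10 plane are populated, and the chlorobenzoic acid may trigger transannular opening of the new epoxide.
Fallback, from 34 back to 35: substrate control is replaced by reagent control with a Shi epoxidation. The conditions are the D-fructose-derived ketone, KHSO5 (as Oxone), a buffer near pH 8 and MeCN–H2O at 0 °C. The dioxirane prefers E-trisubstituted alkenes over Z and electron-poor ones, and it gives R,R epoxides of this substitution pattern. The medium contains no carboxylic acid.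

Further compounds
F1 | step 13 | cis-fused 3-triethylsilyloxy-1,3-diene lactone | O=C1O[C@@H]2[C@H]3C(C)=C(O[Si](CC)(CC)CC)C=C[C@@]3(C)C[C@@H](O[Si](C)(C)C(C)(C)C)[C@H]2C1
F2 | step 13 | ten-membered trienyl triethylsilyl ether | O=C1O[C@@H]2/C=C(/C)\C(O[Si](CC)(CC)CC)=C/C=C(\C)C[C@@H](O[Si](C)(C)C(C)(C)C)[C@H]2C1
F3 | step 3 | racemic adduct (5 plus its enantiomer) | COC1=CC(=O)[C@H]2[C@@H](C)C(O[Si](C(C)C)(C(C)C)C(C)C)=CC[C@@]2(C)C1=O.COC1=CC(=O)[C@@H]2[C@H](C)C(O[Si](C(C)C)(C(C)C)C(C)C)=CC[C@]2(C)C1=O
F4 | step 3 | racemic diol (6 plus its enantiomer) | COC1=C[C@@H](O)[C@H]2[C@@H](C)C(O[Si](C(C)C)(C(C)C)C(C)C)=CC[C@@]2(C)[C@H]1O.COC1=C[C@H](O)[C@@H]2[C@H](C)C(O[Si](C(C)C)(C(C)C)C(C)C)=CC[C@]2(C)[C@@H]1O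
F5 | step 3 | racemic ketol (7 plus its enantiomer) | O=C1C=C[C@H]2[C@@H](C)C(O[Si](C(C)C)(C(C)C)C(C)C)=CC[C@@]2(C)[C@H]1O.O=C1C=C[C@@H]2[C@H](C)C(O[Si](C(C)C)(C(C)C)C(C)C)=CC[C@]2(C)[C@@H]1O
F6 | step 3 | (1S)-camphanate of ketol 7 | O=C1C=C[C@H]2[C@@H](C)C(O[Si](C(C)C)(C(C)C)C(C)C)=CC[C@@]2(C)[C@H]1OC(=O)[C@]3(OC4=O)CC[C@]4(C)C3(C)C
F7 | step 3 | (1S)-camphanate of the enantiomeric ketol | O=C1C=C[C@@H]2[C@H](C)C(O[Si](C(C)C)(C(C)C)C(C)C)=CC[C@]2(C)[C@@H]1OC(=O)[C@]3(OC4=O)CC[C@]4(C)C3(C)C
F0 | step 23 | none | none
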